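**Strategy.** The tetramer is disconnected at its three C4–C8 interflavan bonds into tetra-O-benzylcatechin and three copies of one chain extender, a benzylated flavan-3,4-diol whose ring C is built de novo. The key step makes that ring from 3,5-bis(benzyloxy)phenol and a (2R,3S)-epoxycinnamaldehyde in one operation: magnesium-phenoxide ortho-hydroxyalkylation forges C4–C4a, then phenol oxygen O1 opens the strained oxirane at benzylic C2 with inversion, closing the O1–C2 bond. It exploits the anti relationship of O1 and the 3-hydroxyl across C2–C3 of ring C and the cation-stabilising catechol ring B on C2. The precursor is an open-chain ortho-hydroxyaryl epoxy alcohol. Acetoxonium-directed 4α couplings and deprotection finish.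

Key step: step 3

Remark: the target is read as catechin-(4α→8)-catechin-(4α→8)-catechin-(4α→8)-catechin (every unit 2R,3S, every interflavan bond 3,4-trans). Compounds 6, 7 and 8 are carried as C4 epimer mixtures (C4 undefined in their SMILES), which is immaterial because C4 is ionised in each coupling. The catalyst enantiomer in step 2 is chosen from the steric-shielding model of diarylprolinol silyl ether iminium ions.

**Step 1**
Reactants: 1 3,4-bis(benzyloxy)benzaldehyde
Product: 2 (E)-3-[3,4-bis(benzyloxy)phenyl]prop-2-enal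
Conditions: Ph3P=CHCHO (1.2 equiv), toluene, 80 °C
Reagents that add atoms: (triphenylphosphoranylidene)acetaldehyde, O=CC=P(c1ccccc1)(c1ccccc1)c1ccccc1
Why: Wittig olefination with a stabilised formyl ylide, which should give the (E)-enal because oxaphosphetane formation is reversible and the trans alkene is favoured.

**Step 2**
Reactants: 2 (E)-3-[3,4-bis(benzyloxy)phenyl]prop-2-enal
Product: 3 (2R,3S)-3-[3,4-bis(benzyloxy)phenyl]oxirane-2-carbaldehyde (trans)
Conditions: (R)-2-{bis[3,5-bis(trifluoromethyl)phenyl](trimethylsilyloxy)methyl}pyrrolidine (10 mol %), 35% aq. H2O2 (1.3 equiv), CH2Cl2, rt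
Reagents that add atoms: hydrogen peroxide, OO
Why: Iminium-ion organocatalytic nucleophilic epoxidation of an enal, in which hydroperoxide should add to the β-carbon of the E-iminium ion anti to the C(Ar)2OSiMe3 group and the enamine then closes the oxirane, so the (R)-catalyst should set both centres of the trans-(2R,3S)-epoxide.

**Step 3**
Reactants: 3 (2R,3S)-3-[3,4-bis(benzyloxy)phenyl]oxirane-2-carbaldehyde; 4 3,5-bis(benzyloxy)phenol
Product: 7 (2R,3S,4RS)-5,7-bis(benzyloxy)-2-[3,4-bis(benzyloxy)phenyl]chromane-3,4-diol, via bromomagnesium phenoxide 5 (not isolated), via epoxy alcohol 6 (not isolated)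
Conditions: 4 (1.2 equiv), EtMgBr (1.2 equiv), Et2O then CH2Cl2, 0 °C; 3, −20 → 0 °C; then AcOH (2 equiv), 0 °C → rt
Reagents that add atoms: none
Why: Bromomagnesium phenoxide 5 should add through its ortho carbon to the magnesium-coordinated aldehyde of 3 in a six-membered chelate (ortho-specific phenol–aldehyde hydroxyalkylation), giving 6 after protonation. Acetic acid then frees phenol O1 and activates the oxirane, and O1 attacks benzylic C2 from the rear with release of three-ring strain, the closest known reaction type being the acid-promoted phenol–epoxide cyclisation of 2-(3-aryl-2,3-epoxypropyl)phenols to 2,3-trans-flavan-3-ols. Ring C closes in the 6-endo-tet mode. C2 is set by inversion at the oxirane carbon (S in 6, R in 7) and C3 is carried over unchanged from the catalyst-controlled epoxide, the oxirane oxygen becoming the 3-hydroxyl, so the trans-oxirane maps onto the 2,3-trans pattern, which is also the all-equatorial outcome should the opening acquire cationic character; the C4 carbinol centre forms without control and is erased later. The step needs 6-endo attack at C2 over 5-exo attack at C3, which the 3,4-bis(benzyloxy)phenyl ring B secures by stabilising positive charge at C2 while the C4 carbinol deactivates C3. It also needs C-ortho over O- or para-attack of the phenol, secured by magnesium chelation in a non-coordinating solvent and by the equivalence of the two ortho positions of 4.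

**Step 4**
Reactants: 7 (2R,3S,4RS)-5,7-bis(benzyloxy)-2-[3,4-bis(benzyloxy)phenyl]chromane-3,4-diol
Product: 8 (2R,3R,4RS)-5,7-bis(benzyloxy)-2-[3,4-bis(benzyloxy)phenyl]chromane-3,4-diyl diacetate
Conditions: Ac2O (3 equiv), pyridine, DMAP (5 mol %), CH2Cl2, 0 °C → rt; chromatography on Et3N-deactivated silica
Reagents that add atoms: acetic anhydride, CC(=O)OC(C)=O
Why: DMAP-catalysed acylation of both hydroxyls, which installs the 3-acetate as participating group and the 4-acetate as leaving group for the couplings without touching a stereocentre.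

**Step 5**
Reactants: 9 (+)-catechin
Product: 10 5,7,3',4'-tetra-O-benzyl-(+)-catechin
Conditions: BnBr (4.4 equiv), K2CO3 (5 equiv), DMF, 0 °C → rt
Reagents that add atoms: benzyl bromide, BrCc1ccccc1
Why: Williamson etherification of the four phenols (the aliphatic 3-OH is not deprotonated by K2CO3), which leaves C2 and C3 of the chiral-pool unit untouched.

**Step 6**
Reactants: 8 (2R,3R,4RS)-5,7-bis(benzyloxy)-2-[3,4-bis(benzyloxy)phenyl]chromane-3,4-diyl diacetate; 10 5,7,3',4'-tetra-O-benzyl-(+)-catechin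
Product: 11 [3-O-acetyl-5,7,3',4'-tetra-O-benzylcatechin]-(4α→8)-[5,7,3',4'-tetra-O-benzylcatechin]
Conditions: 10 (4 equiv, excess recovered), TMSOTf (0.2 equiv), CH2Cl2, −78 → −40 °C
Reagents that add atoms: none
Why: Friedel–Crafts alkylation with neighbouring-group participation, in which the Lewis acid ionises the 4-acetate, the 3-acetate on the β face holds the benzylic cation as a cis-fused acetoxonium ion, and C8 of 10 should attack from the α face to give the 3,4-trans (4α→8) bond.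

**Step 7**
Reactants: 8 (2R,3R,4RS)-5,7-bis(benzyloxy)-2-[3,4-bis(benzyloxy)phenyl]chromane-3,4-diyl diacetate; 11 protected dimer
Product: 12 [3-O-acetyl-tetra-O-benzylcatechin]-(4α→8)-[3-O-acetyl-tetra-O-benzylcatechin]-(4α→8)-[tetra-O-benzylcatechin]
Conditions: 11 (3 equiv, excess recovered), TMSOTf (0.2 equiv), CH2Cl2, −78 → −40 °C
Reagents that add atoms: none
Why: The same acetoxonium-directed Friedel–Crafts alkylation, expected at C8 of the upper unit of 11 because the C6 positions are flanked by two benzyloxy groups and C8 of the lower unit is already substituted; the new C4 centre is again set trans to the 3-acetate.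

**Step 8**
Reactants: 8 (2R,3R,4RS)-5,7-bis(benzyloxy)-2-[3,4-bis(benzyloxy)phenyl]chromane-3,4-diyl diacetate; 12 protected trimer
Product: 13 tri-O-acetyl-hexadeca-O-benzyl tetramer, [3-O-acetyl-tetra-O-benzylcatechin]-(4α→8) three times onto tetra-O-benzylcatechin
Conditions: 12 (2.5 equiv, excess recovered), TMSOTf (0.2 equiv), CH2Cl2, −78 → −40 °C
Reagents that add atoms: none
Why: A third acetoxonium-directed Friedel–Crafts alkylation at the free C8 of the top unit of 12, which attaches the last de novo unit with its C4 centre set α by the participating 3-acetate.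

**Step 9**
Reactants: 13 tri-O-acetyl-hexadeca-O-benzyl tetramer
Product: 14 hexadeca-O-benzyl-[catechin-(4α→8)]3-catechin
Conditions: NaOMe (0.5 equiv), MeOH/THF 1:1, 40 °C
Reagents that add atoms: none
Why: Zemplén transesterification, which should remove the three secondary acetates without affecting benzyl ethers, interflavan bonds or stereocentres.

**Step 10**
Reactants: 14 hexadeca-O-benzyl-[catechin-(4α→8)]3-catechin
Product: 15 catechin-(4α→8)-catechin-(4α→8)-catechin-(4α→8)-catechin (target)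
Conditions: H2 (1 atm), Pd(OH)2/C, THF/MeOH/H2O, rt; Sephadex LH-20, lyophilisation
Reagents that add atoms: none
Why: Catalytic hydrogenolysis of all sixteen benzyl ethers under neutral conditions, which should leave the acid-sensitive interflavan bonds and all stereocentres intact.

**Compound list**
1 | 3,4-bis(benzyloxy)benzaldehyde | O=Cc1ccc(OCc2ccccc2)c(OCc2ccccc2)c1 | starting material
2 | (E)-3-[3,4-bis(benzyloxy)phenyl]prop-2-enal | O=C/C=C/c1ccc(OCc2ccccc2)c(OCc2ccccc2)c1 | intermediate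
3 | (2R,3S)-3-[3,4-bis(benzyloxy)phenyl]oxirane-2-carbaldehyde | O=C[C@@H]1O[C@H]1c1ccc(OCc2ccccc2)c(OCc2ccccc2)c1 | intermediate
4 | 3,5-bis(benzyloxy)phenol | Oc1cc(OCc2ccccc2)cc(OCc2ccccc2)c1 | starting material
5 | bromomagnesium 3,5-bis(benzyloxy)phenoxide | Br[Mg]Oc1cc(OCc2ccccc2)cc(OCc2ccccc2)c1 | intermediate
6 | (1RS)-[2-hydroxy-4,6-bis(benzyloxy)phenyl]{(2S,3S)-3-[3,4-bis(benzyloxy)phenyl]oxiran-2-yl}methanol | OC(c1c(O)cc(OCc2ccccc2)cc1OCc1ccccc1)[C@@H]1O[C@H]1c1ccc(OCc2ccccc2)c(OCc2ccccc2)c1 | intermediate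
7 | (2R,3S,4RS)-5,7-bis(benzyloxy)-2-[3,4-bis(benzyloxy)phenyl]chromane-3,4-diol (tetra-O-benzyl flavan-3,4-diol) | O(Cc3ccccc3)c1cc(OCc3ccccc3)c2c(c1)O[C@H](c1ccc(OCc3ccccc3)c(OCc3ccccc3)c1)[C@@H](O)C2O | intermediate
8 | (2R,3R,4RS)-5,7-bis(benzyloxy)-2-[3,4-bis(benzyloxy)phenyl]chromane-3,4-diyl diacetate | O(Cc3ccccc3)c1cc(OCc3ccccc3)c2c(c1)O[C@H](c1ccc(OCc3ccccc3)c(OCc3ccccc3)c1)[C@@H](OC(C)=O)C2OC(C)=O | intermediate
9 | (+)-catechin, (2R,3S) | Oc1cc(O)c2c(c1)O[C@H](c1ccc(O)c(O)c1)[C@@H](O)C2 | starting material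
10 | 5,7,3',4'-tetra-O-benzyl-(+)-catechin | O(Cc3ccccc3)c1cc(OCc3ccccc3)c2c(c1)O[C@H](c1ccc(OCc3ccccc3)c(OCc3ccccc3)c1)[C@@H](O)C2 | intermediate
11 | [3-O-acetyl-tetra-O-benzylcatechin]-(4α→8)-[tetra-O-benzylcatechin] | O(Cc3ccccc3)c1cc(OCc3ccccc3)c2c(c1)O[C@H](c1ccc(OCc3ccccc3)c(OCc3ccccc3)c1)[C@@H](OC(C)=O)[C@@H]2c1c(OCc3ccccc3)cc(OCc3ccccc3)c2c1O[C@H](c1ccc(OCc3ccccc3)c(OCc3ccccc3)c1)[C@@H](O)C2 | intermediate
12 | di-O-acetyl-dodeca-O-benzyl trimer, all (4α→8) | O(Cc3ccccc3)c1cc(OCc3ccccc3)c2c(c1)O[C@H](c1ccc(OCc3ccccc3)c(OCc3ccccc3)c1)[C@@H](OC(C)=O)[C@@H]2c1c(OCc3ccccc3)cc(OCc3ccccc3)c2c1O[C@H](c1ccc(OCc3ccccc3)c(OCc3ccccc3)c1)[C@@H](OC(C)=O)[C@@H]2c1c(OCc3ccccc3)cc(OCc3ccccc3)c2c1O[C@H](c1ccc(OCc3ccccc3)c(OCc3ccccc3)c1)[C@@H](O)C2 | intermediate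
13 | tri-O-acetyl-hexadeca-O-benzyl tetramer, all (4α→8) | O(Cc3ccccc3)c1cc(OCc3ccccc3)c2c(c1)O[C@H](c1ccc(OCc3ccccc3)c(OCc3ccccc3)c1)[C@@H](OC(C)=O)[C@@H]2c1c(OCc3ccccc3)cc(OCc3ccccc3)c2c1O[C@H](c1ccc(OCc3ccccc3)c(OCc3ccccc3)c1)[C@@H](OC(C)=O)[C@@H]2c1c(OCc3ccccc3)cc(OCc3ccccc3)c2c1O[C@H](c1ccc(OCc3ccccc3)c(OCc3ccccc3)c1)[C@@H](OC(C)=O)[C@@H]2c1c(OCc3ccccc3)cc(OCc3ccccc3)c2c1O[C@H](c1ccc(OCc3ccccc3)c(OCc3ccccc3)c1)[C@@H](O)C2 | intermediate
14 | hexadeca-O-benzyl-[catechin-(4α→8)]3-catechin | O(Cc3ccccc3)c1cc(OCc3ccccc3)c2c(c1)O[C@H](c1ccc(OCc3ccccc3)c(OCc3ccccc3)c1)[C@@H](O)[C@@H]2c1c(OCc3ccccc3)cc(OCc3ccccc3)c2c1O[C@H](c1ccc(OCc3ccccc3)c(OCc3ccccc3)c1)[C@@H](O)[C@@H]2c1c(OCc3ccccc3)cc(OCc3ccccc3)c2c1O[C@H](c1ccc(OCc3ccccc3)c(OCc3ccccc3)c1)[C@@H](O)[C@@H]2c1c(OCc3ccccc3)cc(OCc3ccccc3)c2c1O[C@H](c1ccc(OCc3ccccc3)c(OCc3ccccc3)c1)[C@@H](O)C2 | intermediate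
15 | catechin-(4α→8)-catechin-(4α→8)-catechin-(4α→8)-catechin (CNP0236700.2) | Oc1cc(O)c2c(c1)O[C@H](c1ccc(O)c(O)c1)[C@@H](O)[C@@H]2c1c(O)cc(O)c2c1O[C@H](c1ccc(O)c(O)c1)[C@@H](O)[C@@H]2c1c(O)cc(O)c2c1O[C@H](c1ccc(O)c(O)c1)[C@@H](O)[C@@H]2c1c(O)cc(O)c2c1O[C@H](c1ccc(O)c(O)c1)[C@@H](O)C2 | target

**Totals.** Total step count: 10. Longest linear sequence: 9 steps (steps 1, 2, 3, 4, 6, 7, 8, 9, 10).

**Steps most likely to fail**

1. Step 3 (key step). The magnesium phenoxide may add too slowly, so that the Lewis-acidic medium opens the oxirane with bromide or rearranges the epoxy aldehyde before the C–C bond forms. After protonation, the electron-rich benzylic carbinol may ionise to an ortho-quinone methide and oligomerise, or acetate may open the oxirane in competition with O1. Fallback: the C4–C4a bond would be made with a preformed aryl anion and the ring closure run as a separate operation. Setting out from 4, ortho-bromination (NBS, cat. i-Pr2NH, CH2Cl2, 0 °C) would give 2-bromo-3,5-bis(benzyloxy)phenol F1. Deprotonation and bromine–lithium exchange (MeLi, then t-BuLi, THF, −78 °C) and addition of 3 would give epoxy alcohol 6 after neutral work-up. Exposure of 6 to PPTS (cat.) in CH2Cl2 at 0 °C should close ring C, and the route is rejoined at 7.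

2. Step 8 (the same applies to steps 6 and 7). The electrophile may self-condense through its own free C8, the product may be over-extended, attack may stray to C6, and much of the valuable trimer must be used in excess and recovered. Fallback: a C8 cap on the electrophile would allow an equimolar coupling. Setting out from 8, NBS (CH2Cl2, −20 °C) would give (2R,3R,4RS)-8-bromo-5,7-bis(benzyloxy)-2-[3,4-bis(benzyloxy)phenyl]chromane-3,4-diyl diacetate F2. Coupling of F2 with 12 (1:1, BF3·OEt2 or TMSOTf, CH2Cl2, −78 °C) would give the 8-bromo tri-O-acetyl-hexadeca-O-benzyl tetramer F3. Methanolysis (NaOMe, MeOH/THF) would give the 8-bromo hexadeca-O-benzyl tetramer F4. Hydrogenolysis in the presence of Et3N (H2, Pd(OH)2/C) would remove bromine and benzyl groups together, and the route is rejoined at 15.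

3. Step 2. Iminium formation from the electron-rich enal may be slow, and the aryl oxirane may be opened by water or peroxide under the reaction conditions, with loss of yield and of enantiomeric and trans/cis purity. Fallback: reagent-controlled epoxidation of the allylic alcohol. Setting out from 2, Luche reduction (NaBH4, CeCl3·7H2O, MeOH, 0 °C) would give (E)-3-[3,4-bis(benzyloxy)phenyl]prop-2-en-1-ol F5. Sharpless asymmetric epoxidation (Ti(OiPr)4, L-(+)-diisopropyl tartrate, t-BuOOH, 4 Å molecular sieves, CH2Cl2, −20 °C) would give [(2S,3S)-3-[3,4-bis(benzyloxy)phenyl]oxiran-2-yl]methanol F6. Buffered oxidation (Dess–Martin periodinane, NaHCO3, CH2Cl2, 0 °C) would return the route to 3.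

**Further compounds**
F1 | step 3 | 2-bromo-3,5-bis(benzyloxy)phenol | Oc1cc(OCc2ccccc2)cc(OCc2ccccc2)c1Br
F2 | step 8 | (2R,3R,4RS)-8-bromo-5,7-bis(benzyloxy)-2-[3,4-bis(benzyloxy)phenyl]chromane-3,4-diyl diacetate | O(Cc3ccccc3)c1cc(OCc3ccccc3)c2c(c1Br)O[C@H](c1ccc(OCc3ccccc3)c(OCc3ccccc3)c1)[C@@H](OC(C)=O)C2OC(C)=O
F3 | step 8 | 8-bromo tri-O-acetyl-hexadeca-O-benzyl tetramer, all (4α→8) | O(Cc3ccccc3)c1cc(OCc3ccccc3)c2c(c1Br)O[C@H](c1ccc(OCc3ccccc3)c(OCc3ccccc3)c1)[C@@H](OC(C)=O)[C@@H]2c1c(OCc3ccccc3)cc(OCc3ccccc3)c2c1O[C@H](c1ccc(OCc3ccccc3)c(OCc3ccccc3)c1)[C@@H](OC(C)=O)[C@@H]2c1c(OCc3ccccc3)cc(OCc3ccccc3)c2c1O[C@H](c1ccc(OCc3ccccc3)c(OCc3ccccc3)c1)[C@@H](OC(C)=O)[C@@H]2c1c(OCc3ccccc3)cc(OCc3ccccc3)c2c1O[C@H](c1ccc(OCc3ccccc3)c(OCc3ccccc3)c1)[C@@H](O)C2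
F4 | step 8 | 8-bromo hexadeca-O-benzyl tetramer, all (4α→8) | O(Cc3ccccc3)c1cc(OCc3ccccc3)c2c(c1Br)O[C@H](c1ccc(OCc3ccccc3)c(OCc3ccccc3)c1)[C@@H](O)[C@@H]2c1c(OCc3ccccc3)cc(OCc3ccccc3)c2c1O[C@H](c1ccc(OCc3ccccc3)c(OCc3ccccc3)c1)[C@@H](O)[C@@H]2c1c(OCc3ccccc3)cc(OCc3ccccc3)c2c1O[C@H](c1ccc(OCc3ccccc3)c(OCc3ccccc3)c1)[C@@H](O)[C@@H]2c1c(OCc3ccccc3)cc(OCc3ccccc3)c2c1O[C@H](c1ccc(OCc3ccccc3)c(OCc3ccccc3)c1)[C@@H](O)C2
F5 | step 2 | (E)-3-[3,4-bis(benzyloxy)phenyl]prop-2-en-1-ol | OC/C=C/c1ccc(OCc2ccccc2)c(OCc2ccccc2)c1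
F6 | step 2 | [(2S,3S)-3-[3,4-bis(benzyloxy)phenyl]oxiran-2-yl]methanol | OC[C@@H]1O[C@H]1c1ccc(OCc2ccccc2)c(OCc2ccccc2)c1
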